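**Plan**

1. Ring numbering used below: C1 = quaternary carbon (CH3, chlorovinyl), C2 = its CH2 neighbour, C3 = CBr(CH2Br), C4 = CHCl, C5 = CH2, C6 = CHCl next to C1.
2. Retrosynthesis: Br2 is removed from C3/CH2 (exocyclic C3=CH2); C4–Cl is traced to an axial allylic C4–OH (SN2); C3=CH2 and C4–OH to a C3 ketone from allylic oxidation of a C4=C5 cyclohexene; Z-CH=CHCl to CHO; last, the ring is cut at C2–C3 and C6–C1 (retro-Diels–Alder) into methacrolein (C1, C2) and (E)-1-chlorobuta-1,3-diene (C3–C6).
3. Enabling feature: C1/C2 are a 1,1-disubstituted two-carbon unit whose C1 carries a formyl-derived branch, and the neopentyl C6–Cl sits on the ring carbon next to C1 and cis to that branch. This is the ortho, endo pattern of a 1-chlorodiene adding to a 2-substituted acrolein, so the C–Cl bond that cannot be made by substitution next to a quaternary carbon arrives with the diene.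
4. Forward order: diene, then the cyclohexene ring (the only ring-forming event), then the chlorovinyl arm, then oxygenation at C3 and C4, exocyclic methylene, C4 chloride, dibromide.
5. Stereochemistry: C1 from the chiral boron Lewis acid; C6 from diene geometry and the endo rule; C4 from axial Rubottom attack on the chair fixed by C1/C6, then inversion; C3 from axial opening of the bromonium ion on the same chair; the Z alkene from syn hydroboration and protonolysis of a chloroalkyne.

Key step: step 2

Assumption (sense of induction): N-protonated (R)-1-(2-methylphenyl)-3,3-diphenyltetrahydro-1H,3H-pyrrolo[1,2-c][1,3,2]oxazaborole is taken to expose the Si face of the α-carbon of bound methacrolein, the mirror image of the sense known for its (S)-enantiomer with 2-substituted acroleins; if the sense is the reverse, the (S)-enantiomer is used and nothing else changes.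

**Step 1**
Reactants: 1 (E)-1,2-dichloroethene; 2 4,4,5,5-tetramethyl-2-vinyl-1,3,2-dioxaborolane
Product: 3 (E)-1-chlorobuta-1,3-diene
Conditions: Pd(PPh3)4 (3 mol%), K3PO4, diglyme/H2O, 60 °C, sealed vessel, dichloroethene in fourfold excess; product distilled out over BHT
Reagents that add atoms: none
Why: Suzuki–Miyaura cross-coupling, in which zerovalent palladium inserts into one C–Cl bond of the activated dichloroalkene and couples with retention of the E geometry; the excess of the dichloroalkene and the lower reactivity of the more electron-rich chlorodiene should hold the reaction at monocoupling.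

**Step 2**
Reactants: 3 (E)-1-chlorobuta-1,3-diene; 4 methacrolein
Product: 5 (1S,2S)-2-chloro-1-methylcyclohex-3-ene-1-carbaldehyde
Conditions: (R)-1-(2-methylphenyl)-3,3-diphenyltetrahydro-1H,3H-pyrrolo[1,2-c][1,3,2]oxazaborole (20 mol%) protonated with Tf2NH (18 mol%), CH2Cl2, −78 to −40 °C, diene in threefold excess
Reagents that add atoms: none
Why: The N-protonated oxazaborolidine binds the formyl oxygen of s-trans methacrolein and lowers its LUMO, so that a concerted but asynchronous [4+2] cycloaddition occurs in which the unsubstituted diene terminus bonds first to the enal CH2 and the chlorine-bearing terminus, its developing positive character stabilised by the chlorine lone pairs, closes onto the α-carbon (ortho regiochemistry). The closest known reaction type is the oxazaborolidinium-catalysed Diels–Alder reaction of 2-substituted acroleins (methacrolein, 2-bromoacrolein) with acyclic 1,3-dienes. The six-membered carbocycle is closed by suprafacial–suprafacial [4+2] cycloaddition, both ring bonds (enal CH2 to diene CH2 terminus, quaternary carbon to CHCl) forming in one transition state. The quaternary centre is controlled by the catalyst, which screens one enantioface of the bound enal so that the diene adds to the Si face of the α-carbon of methacrolein; the CHCl centre is controlled by the E geometry of the diene together with the endo orientation of the formyl group (methyl exo), which places Cl cis to CHO. The step needs ortho regioselectivity (secured because the only donor substituent sits on the terminus that must bond to the α-carbon), endo selectivity (secondary overlap of the coordinated formyl group, with no bridging CH2 to oppose it as in cyclopentadiene) and enantioface selectivity (catalyst); any Z diene cannot reach the s-cis conformation and is left behind.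

**Step 3**
Reactants: 5 (1S,2S)-2-chloro-1-methylcyclohex-3-ene-1-carbaldehyde
Product: 6 (3S,4S)-3-chloro-4-ethynyl-4-methylcyclohex-1-ene
Conditions: dimethyl (1-diazo-2-oxopropyl)phosphonate (1.5 equiv), K2CO3, MeOH, 0 °C to rt
Reagents that add atoms: dimethyl (1-diazo-2-oxopropyl)phosphonate, CC(=O)C(=[N+]=[N-])P(=O)(OC)OC
Why: Seyferth–Gilbert homologation in its Ohira–Bestmann form converts the hindered, non-enolisable aldehyde into the terminal alkyne under mild carbonate conditions that cannot epimerise the quaternary centre and that the allylic chloride, deactivated by the adjacent quaternary carbon, should tolerate.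

**Step 4**
Reactants: 6 (3S,4S)-3-chloro-4-ethynyl-4-methylcyclohex-1-ene
Product: 8 (3S,4S)-3-chloro-4-(chloroethynyl)-4-methylcyclohex-1-ene, via lithium acetylide 7 (not isolated)
Conditions: LiN(SiMe3)2, THF, −78 °C; then N-chlorosuccinimide, −78 to 0 °C
Reagents that add atoms: N-chlorosuccinimide, O=C1CCC(=O)N1Cl
Why: Deprotonation of the terminal alkyne and electrophilic chlorination of the lithium acetylide by N-chlorosuccinimide is the standard route to 1-chloroalkynes, and the amide base at −78 °C should leave the allylic chloride and ring alkene untouched.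

**Step 5**
Reactants: 8 (3S,4S)-3-chloro-4-(chloroethynyl)-4-methylcyclohex-1-ene
Product: 10 (3S,4S)-3-chloro-4-[(Z)-2-chloroethenyl]-4-methylcyclohex-1-ene, via alkenylborane 9 (not isolated)
Conditions: Cy2BH (1.05 equiv), THF, 0 °C; then AcOH, rt
Reagents that add atoms: none
Why: Syn hydroboration of the 1-chloroalkyne by the hindered dialkylborane puts boron on the chlorine-bearing carbon, and protonolysis of the alkenyl C–B bond by acetic acid with retention then gives the Z-1-chloroalkene (Zweifel–Brown hydroboration–protonolysis), the cis-disubstituted ring alkene being much slower towards Cy2BH.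

**Step 6**
Reactants: 10 (3S,4S)-3-chloro-4-[(Z)-2-chloroethenyl]-4-methylcyclohex-1-ene
Product: 12 (4S,5S)-4-chloro-5-[(Z)-2-chloroethenyl]-5-methylcyclohex-2-en-1-one, via allylic tert-butyl peroxide 11 (not isolated)
Conditions: Rh2(cap)4 (dirhodium tetracaprolactamate, 1 mol%), t-BuOOH (70% in water, 5 equiv), 1,2-dichloroethane, 40 °C
Reagents that add atoms: tert-butyl hydroperoxide, CC(C)(C)OO
Why: Dirhodium caprolactamate/t-BuOOH allylic C–H oxidation, in which the tert-butylperoxyl radical abstracts hydrogen from the unhindered allylic CH2 (C3) and not from the neopentyl, chlorine-deactivated C6–H, peroxyl capture at the same terminus gives the mixed peroxide, and its Kornblum–DeLaMare collapse gives the enone without touching a stereocentre.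

**Step 7**
Reactants: 12 (4S,5S)-4-chloro-5-[(Z)-2-chloroethenyl]-5-methylcyclohex-2-en-1-one
Product: 15 (2S,4S,5S)-4-chloro-5-[(Z)-2-chloroethenyl]-2-hydroxy-5-methylcyclohexan-1-one, via triethylsilyl enol ether 13 (not isolated), via silyloxy ketone 14 (not isolated)
Conditions: RhCl(PPh3)3 (2 mol%), Et3SiH, PhMe, 50 °C; solvent exchange; mCPBA, NaHCO3, CH2Cl2, −20 °C; then 1 M HCl, THF, 0 °C
Reagents that add atoms: mCPBA (3-chloroperoxybenzoic acid), OOC(=O)c1cccc(Cl)c1
Why: Ojima 1,4-hydrosilylation with monovalent rhodium gives the regiodefined C3(OSi)=C4 silyl enol ether, and Rubottom oxidation then delivers oxygen to C4 along the axial trajectory from the face opposite the axial chlorovinyl group on C1, so the new C4–O bond is axial and trans to the C6 chlorine.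

**Step 8**
Reactants: 15 (2S,4S,5S)-4-chloro-5-[(Z)-2-chloroethenyl]-2-hydroxy-5-methylcyclohexan-1-one
Product: 16 (1S,4S,5S)-5-chloro-4-[(Z)-2-chloroethenyl]-4-methyl-2-methylidenecyclohexan-1-ol
Conditions: Ph3PCH3Br (3.5 equiv), KOtBu (3.3 equiv), THF, 0 °C to rt
Reagents that add atoms: methyltriphenylphosphonium bromide, C[P+](c1ccccc1)(c1ccccc1)c1ccccc1.[Br-]
Why: Wittig methylenation with excess ylide (phosphonium salt kept in slight excess over base so that no free tert-butoxide attacks the Z-chloroalkene) converts the ketone into the exocyclic alkene while the hydroxyl is carried as its alkoxide, which disfavours enolisation towards C4 and so keeps that centre intact.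

**Step 9**
Reactants: 16 (1S,4S,5S)-5-chloro-4-[(Z)-2-chloroethenyl]-4-methyl-2-methylidenecyclohexan-1-ol
Product: 17 (1S,2S,4R)-2,4-dichloro-1-[(Z)-2-chloroethenyl]-1-methyl-5-methylidenecyclohexane
Conditions: PPh3, hexachloroacetone, CH2Cl2, 0 °C
Reagents that add atoms: hexachloroacetone, ClC(Cl)(Cl)C(=O)C(Cl)(Cl)Cl
Why: Appel-type chlorination (PPh3/hexachloroacetone, conditions developed for allylic alcohols) displaces the axial oxyphosphonium group by chloride in an SN2 reaction with inversion and little allylic transposition, giving the equatorial C4 chloride cis to the C6 chlorine.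

**Step 10**
Reactants: 17 (1S,2S,4R)-2,4-dichloro-1-[(Z)-2-chloroethenyl]-1-methyl-5-methylidenecyclohexane
Product: 18 (1S,2R,4S,5S)-1-bromo-1-(bromomethyl)-2,4-dichloro-5-[(Z)-2-chloroethenyl]-5-methylcyclohexane (target)
Conditions: Br2 (1.0 equiv), CH2Cl2, −78 °C, dark
Reagents that add atoms: bromine, BrBr
Why: Electrophilic anti addition of bromine to the 1,1-disubstituted alkene (far more reactive than the chlorine-deactivated chloroalkene), in which the bromonium ion forms on the exposed equatorial face and bromide opens it at the tertiary carbon along the axial trajectory, which should give the axial C3–Br bond and equatorial CH2Br group of the target.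

**Compound list**

1 | (E)-1,2-dichloroethene | Cl/C=C/Cl | starting material
2 | 4,4,5,5-tetramethyl-2-vinyl-1,3,2-dioxaborolane | C=CB1OC(C)(C)C(C)(C)O1 | starting material
3 | (E)-1-chlorobuta-1,3-diene | Cl/C=C/C=C | intermediate
4 | methacrolein (2-methylprop-2-enal) | CC(=C)C=O | starting material
5 | (1S,2S)-2-chloro-1-methylcyclohex-3-ene-1-carbaldehyde | C[C@@]1(C=O)CCC=C[C@@H]1Cl | intermediate
6 | (3S,4S)-3-chloro-4-ethynyl-4-methylcyclohex-1-ene | C[C@@]1(C#C)CCC=C[C@@H]1Cl | intermediate
7 | lithium [(1S,2S)-2-chloro-1-methylcyclohex-3-en-1-yl]ethynide | C[C@@]1(C#C[Li])CCC=C[C@@H]1Cl | intermediate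
8 | (3S,4S)-3-chloro-4-(chloroethynyl)-4-methylcyclohex-1-ene | C[C@@]1(C#CCl)CCC=C[C@@H]1Cl | intermediate
9 | {(Z)-1-chloro-2-[(1S,2S)-2-chloro-1-methylcyclohex-3-en-1-yl]ethenyl}dicyclohexylborane | C[C@@]1(/C=C(\Cl)B(C2CCCCC2)C2CCCCC2)CCC=C[C@@H]1Cl | intermediate
10 | (3S,4S)-3-chloro-4-[(Z)-2-chloroethenyl]-4-methylcyclohex-1-ene | C[C@@]1(/C=C\Cl)CCC=C[C@@H]1Cl | intermediate
11 | tert-butyl (4S,5S)-4-chloro-5-[(Z)-2-chloroethenyl]-5-methylcyclohex-2-en-1-yl peroxide (either C1 epimer) | C[C@@]1(/C=C\Cl)CC(OOC(C)(C)C)C=C[C@@H]1Cl | intermediate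
12 | (4S,5S)-4-chloro-5-[(Z)-2-chloroethenyl]-5-methylcyclohex-2-en-1-one | C[C@@]1(/C=C\Cl)CC(=O)C=C[C@@H]1Cl | intermediate
13 | {[(4S,5S)-4-chloro-5-[(Z)-2-chloroethenyl]-5-methylcyclohex-1-en-1-yl]oxy}triethylsilane | C[C@@]1(/C=C\Cl)CC(O[Si](CC)(CC)CC)=CC[C@@H]1Cl | intermediate
14 | (2S,4S,5S)-4-chloro-5-[(Z)-2-chloroethenyl]-5-methyl-2-[(triethylsilyl)oxy]cyclohexan-1-one | C[C@@]1(/C=C\Cl)CC(=O)[C@@H](O[Si](CC)(CC)CC)C[C@@H]1Cl | intermediate
15 | (2S,4S,5S)-4-chloro-5-[(Z)-2-chloroethenyl]-2-hydroxy-5-methylcyclohexan-1-one | C[C@@]1(/C=C\Cl)CC(=O)[C@@H](O)C[C@@H]1Cl | intermediate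
16 | (1S,4S,5S)-5-chloro-4-[(Z)-2-chloroethenyl]-4-methyl-2-methylidenecyclohexan-1-ol | C[C@@]1(/C=C\Cl)CC(=C)[C@@H](O)C[C@@H]1Cl | intermediate
17 | (1S,2S,4R)-2,4-dichloro-1-[(Z)-2-chloroethenyl]-1-methyl-5-methylidenecyclohexane | C[C@@]1(/C=C\Cl)CC(=C)[C@H](Cl)C[C@@H]1Cl | intermediate
18 | (1S,2R,4S,5S)-1-bromo-1-(bromomethyl)-2,4-dichloro-5-[(Z)-2-chloroethenyl]-5-methylcyclohexane | C[C@@]1(/C=C\Cl)C[C@@](Br)(CBr)[C@H](Cl)C[C@@H]1Cl | target

**Totals and risks**

Total step count: 10. Longest linear sequence: 10 steps (from 1 and 2 to 18).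

Steps most likely to fail:

Step 2. The halogen-deactivated diene may turn over too slowly on the chiral boron cation, or endo and enantioface control may erode at the temperature needed for conversion. The fallback sets out from 3 and 4. A cycloaddition promoted by the achiral Lewis acid MeAlCl2 (20 mol%, CH2Cl2, −78 to −20 °C) should give the racemic cis adduct, that is 5 together with its enantiomer (1R,2R)-2-chloro-1-methylcyclohex-3-ene-1-carbaldehyde F1. Condensation of the mixture with commercial (1R,2R)-N,N'-dimethyl-1,2-diphenylethane-1,2-diamine (4 Å sieves, Et2O) should give the diastereomeric imidazolidines (4R,5R)-2-[(1S,2S)-2-chloro-1-methylcyclohex-3-en-1-yl]-1,3-dimethyl-4,5-diphenylimidazolidine F2 and (4R,5R)-2-[(1R,2R)-2-chloro-1-methylcyclohex-3-en-1-yl]-1,3-dimethyl-4,5-diphenylimidazolidine F3, which are separated by chromatography or crystallisation. Hydrolysis of F2 (dilute aqueous HCl, Et2O, 0 °C) returns the route to 5.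

Step 6. Hydrogen abstraction or peroxyl capture may occur at the wrong allylic terminus, or the chloroalkene may be attacked by oxygen radicals. The fallback sets out from 10 and replaces the radical pathway by a pericyclic one. With SeO2 (catalytic)/t-BuOOH in CH2Cl2, the selenium electrophile should add to C5 so that positive charge develops at C4, remote from chlorine. The ene step takes the C3 hydrogen, and the [2,3]-sigmatropic shift returns the double bond to C4=C5 and places oxygen on C3. This gives the allylic alcohol (4S,5S)-4-chloro-5-[(Z)-2-chloroethenyl]-5-methylcyclohex-2-en-1-ol F4 (either C1 epimer). Oxidation with Dess–Martin periodinane (CH2Cl2, rt) brings the route back to 12.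

Step 10. The axial approach of bromide to C3 passes the axial chlorovinyl group on C1, so the bromonium ion may be opened with the opposite facial sense and give the C3 epimer. The fallback sets out from 17. If bromination delivers the epimeric dibromide (1R,2R,4S,5S)-1-bromo-1-(bromomethyl)-2,4-dichloro-5-[(Z)-2-chloroethenyl]-5-methylcyclohexane F5, the crude dibromide is equilibrated thermally (1,2-dichloroethane or MeCN, 60–80 °C, dark). This uses the known 1,2-bromine shift (mutarotation) of vicinal dibromides, which inverts only the CBr(CH2Br) carbon. The target, with equatorial CH2Br and axial Br, should be the thermodynamically preferred epimer because the alternative places CH2Br syn-axial to the chlorovinyl group. The route comes back at 18.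

**Further compounds**

F1 | step 2 | (1R,2R)-2-chloro-1-methylcyclohex-3-ene-1-carbaldehyde | C[C@]1(C=O)CCC=C[C@H]1Cl
F2 | step 2 | (4R,5R)-2-[(1S,2S)-2-chloro-1-methylcyclohex-3-en-1-yl]-1,3-dimethyl-4,5-diphenylimidazolidine | CN1[C@H](c2ccccc2)[C@H](N(C)C1[C@]3(C)CCC=C[C@@H]3Cl)c2ccccc2
F3 | step 2 | (4R,5R)-2-[(1R,2R)-2-chloro-1-methylcyclohex-3-en-1-yl]-1,3-dimethyl-4,5-diphenylimidazolidine | CN1[C@H](c2ccccc2)[C@H](N(C)C1[C@@]3(C)CCC=C[C@H]3Cl)c2ccccc2
F4 | step 6 | (4S,5S)-4-chloro-5-[(Z)-2-chloroethenyl]-5-methylcyclohex-2-en-1-ol (either C1 epimer) | C[C@@]1(/C=C\Cl)CC(O)C=C[C@@H]1Cl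
F5 | step 10 | (1R,2R,4S,5S)-1-bromo-1-(bromomethyl)-2,4-dichloro-5-[(Z)-2-chloroethenyl]-5-methylcyclohexane | C[C@@]1(/C=C\Cl)C[C@](Br)(CBr)[C@H](Cl)C[C@@H]1Cl
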